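Assumption: the target is taken to be the structure of the SMILES string, methyl 4-[(2R,5S)-5-[(3E,11E)-12-bromododeca-3,11-dien-1-yn-1-yl]oxolan-2-yl]butanoate; diazomethane is used as a fresh ethereal solution made from N-methyl-N-nitroso-4-methylbenzenesulfonamide and KOH.

## Analysis of the target

The target is a C20 chain, numbered here from the ester carbon C1 to the brominated carbon C20, and its only ring is an oxolane made of O, C5, C6, C7 and C8. C5 carries a three-methylene arm ending in the methyl ester (C4 to C1). C8 carries the unsaturated arm: the C9≡C10 alkyne conjugated to the E C11=C12 alkene, six methylenes (C13 to C18) and the terminal E bromoalkene C19=C20. The two stereocentres are C5 (R) and C8 (S); they flank the ring oxygen and their substituents lie on opposite faces of the ring, a 2,5-trans arrangement. The sensitive groups are the E bromoalkene (reactive towards low-valent metals and hydride reagents), the conjugated enyne, the methyl ester and the C8–H bond, which is both propargylic and next to oxygen. The main difficulty is the trans relationship across the oxygen: the target has only methylenes at C6 and C7, so nothing in the ring can relay stereochemistry from one centre to the other. A second difficulty is joining the enyne without touching the bromoalkene. The strategy rests on the oxygen that links C5 and C8. If that oxygen carries an allyl group while it is still an ether on C8, the allyl group can be passed from oxygen to C5 in the ring-forming step and becomes C4 and C3 of the ester arm, with C6 temporarily a ketone.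

## Retrosynthetic reasoning

C10–C11. The target 26 is cut between the alkyne carbon C10 and the alkene carbon C11, which gives the terminal alkyne 20 and the bromo-iodo-diene 25. This is the most convergent cut: all ten carbons of the lipid tail arrive in one piece, both alkene geometries are already fixed in 25, and the fragile bromoalkene enters in the last step. The forward coupling has to discriminate between the carbon–iodine and the carbon–bromine bond of 25.

C11–halogen and C20–halogen. Diene 25 is traced through bromo-enyne 23 to the symmetrical diyne 21. Each carbon–halogen bond comes from syn hydrometallation of a terminal alkyne followed by halogenolysis with retention, so both E geometries follow from the mechanism. The bromide is installed first so that the weaker carbon–iodine bond never meets the metal hydride.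

C9–C10. Alkyne 20 is cut to aldehyde 19 by a one-carbon homologation, and 19 goes back through alcohol 18 to silyl ether 17. The alkyne is introduced this late because it would not survive the metathesis, hydrogenation and tin hydride steps that build the other arm.

C6 oxygenation. A ketone is added retrosynthetically at C6: 17 comes from thionocarbonate 16, alcohol 15 and ketone 14. The carbonyl is not part of the target; it is the handle that makes C5 a carbene carbon in the key step, and a radical deoxygenation removes it.

C3=C2. Keto ester 14 comes from enoate 13, which is cut at the alkene into allyl ketone 11 and methyl acrylate 12. The allyl group of 11 supplies C4 and C3 only; its terminal carbon is exchanged for the C2–C1 unit of 12, so the chain reaches the correct length after hydrogenation.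

O–C5 and C5–C4 (key disconnection). Oxolanone 11 is cut at the ring bond O–C5 and at the exocyclic bond C5–C4. That leads to diazoketone 8, in which C5 is the diazo carbon and the allyl group sits on the C8 oxygen, via copper carbene 9 and oxonium ylide 10. One operation forms the ring, the C5–C4 bond and the C5 stereocentre, and the only stereochemical input is the C8 centre. The forward step must give the ylide in preference to other carbene pathways and must deliver the allyl group trans to the C8 substituent.

C5–C6, O–allyl, O–Si and the first reduction. Diazoketone 8 comes from acid 6 through mixed anhydride 7 by acylation of a one-carbon diazo unit. Acid 6 comes from ester 5, 5 from alcohol 3 and imidate 4, 3 from diol 2, and 2 from dimethyl (S)-malate 1. The malate carbinol becomes C8, so the absolute configuration of the whole molecule is bought with the starting material.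

## Alternatives that were turned down

Alternative 1: Here the C9≡C10 triple bond is the strategic bond. It is made by alkyne metathesis, and the reaction is made intramolecular by joining the two halves as an ester between the C1 carboxyl and a hydroxyl on C19. The tethered diyne A1, with a methyl cap on each alkyne, would be treated with Mo(≡C-C6H4-4-OMe)(OSiPh3)3 and 5 Å molecular sieves. The two alkynes exchange, a volatile C4 alkyne leaves, and the 19-membered macrolactone A2 forms (ring size counted through the oxolane oxygen). In its favour, ring closure avoids the homodimers of an intermolecular alkyne metathesis, catalysts of this type tolerate esters, ethers and alkenes, and the enyne geometry is set beforehand. Methanolysis of the lactone would later give the methyl ester for free. Against it, the tether is built only to be cut. After ring opening the C19 alcohol still has to be oxidised and homologated to the E bromoalkene (C20), so the alkene geometry of the most sensitive group is decided in the last step. A propargylic ether alkyne and a conjugated enyne are both demanding metathesis partners. Above all, this alternative does not address the trans oxolane, which must be made by other chemistry before A1 exists. It is stronger on one point: it never has two vinyl halides in one substrate, so it avoids the chemoselectivity problem of the final coupling chosen here. The chosen strategy accepts that risk in return for a one-step C10–C11 bond formation, and it spends its key step on the stereochemical problem.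

Alternative 2: The oxolane is cut at O–C8 and both ring stereocentres are traced to the meso diepoxide A3. Chiral Co(salen)(OAc), a trivalent cobalt complex in which salen is N,N'-bis(3,5-di-tert-butylsalicylidene)cyclohexane-1,2-diaminate, would catalyse hydrolytic opening of the S epoxide only. The secondary hydroxyl so formed attacks the internal carbon of the remaining R epoxide with inversion, in a 5-exo closure, to give the C2-symmetric diol A4. In its favour, a catalyst sets both stereocentres in one operation from an achiral C6 precursor, with no chiral pool and no diazo chemistry. It reaches the ring in far fewer steps than the chosen route, and on that point it is stronger. Against it, A4 has two identical hydroxymethyl arms. Differentiating them by monoprotection is statistical. One arm then needs three more carbons (C3 to C1) attached to C4, which means activation and carbon–carbon bond formation at a primary carbon next to the ring oxygen. Double epoxidation of the parent diene gives a mixture of meso and racemic diepoxide, and the racemic part would lead to cis ring unless it is removed. The closure also has to favour 5-exo over 6-endo. The chosen strategy gives a ring whose two arms are different from the start (allyl and silyloxymethyl) and forms C5–C4 in the ring-forming step. It pays for this with a longer precursor synthesis and the removal of the C6 ketone.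

Alternative 3: The bonds O–C5 and C4–C3 are cut together, which leads to the alkenol A5, an S propargylic alcohol with a silyl-capped alkyne and a terminal C5=C4 alkene. Under aerobic conditions with Co(CF3COCHCOCH3)2, a divalent cobalt complex, and a hydrogen-atom donor, the hydroxyl would add to the alkene in a 5-exo closure. The primary radical released at C4 would be trapped by an acrylate ester, and hydrogen-atom transfer would then give the oxolane ester A6. In its favour, one step would deliver the ring, the trans C5 centre, the whole C1 to C4 arm and a protected alkyne. Aerobic cobalt cyclisations of pent-4-en-1-ols are known to be strongly 2,5-trans selective. On step economy this alternative is clearly stronger than the chosen route, possibly by half. Against it, the outcome depends on a three-way competition at the C4 radical: capture by oxygen, direct reduction by the donor, and addition to the acrylate. Only the last is wanted, and the adduct radical must then be reduced before it adds to more acrylate. The enantiopure propargylic alcohol A5 needs its own asymmetric step, and the silyl group has to be removed afterwards. The chosen strategy offers predictability in exchange for length: its ring-forming step is a concerted sigmatropic shift whose stereochemical course is fixed by geometry, not by the relative rates of radical trapping.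

Key step: step 6

## Route

Step 1
Reactants: 1 dimethyl (S)-malate
Product: 2 methyl (3S)-3,4-dihydroxybutanoate
Conditions: BH3·SMe2 (1.0 equiv), NaBH4 (5 mol %), THF, 0 °C → rt; MeOH quench
Reagents that add atoms: none
Why: Hydroxyl-directed borane reduction: the free hydroxyl forms an alkoxyborane that delivers hydride through a five-membered chelate to the neighbouring ester only, with NaBH4 as catalyst, so the distal ester should survive. The stereocentre is not touched.

Step 2
Reactants: 2 methyl (3S)-3,4-dihydroxybutanoate
Product: 3 methyl (3S)-4-[(tert-butyldiphenylsilyl)oxy]-3-hydroxybutanoate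
Conditions: TBDPSCl (1.05 equiv), imidazole, CH2Cl2, 0 °C
Reagents that add atoms: tert-butyl(chloro)diphenylsilane, CC(C)(C)[Si](Cl)(c1ccccc1)c1ccccc1
Why: Silylation of a 1,2-diol with a bulky chlorosilane is selective for the primary hydroxyl. The TBDPS ether is chosen because it tolerates the later acid, base, hydride and radical steps.

Step 3
Reactants: 3 methyl (3S)-4-[(tert-butyldiphenylsilyl)oxy]-3-hydroxybutanoate; 4 allyl 2,2,2-trichloroacetimidate
Product: 5 methyl (3S)-3-(allyloxy)-4-[(tert-butyldiphenylsilyl)oxy]butanoate
Conditions: 4 (1.5 equiv), TfOH (cat.), cyclohexane/CH2Cl2, rt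
Reagents that add atoms: none
Why: Acid-catalysed O-allylation with a trichloroacetimidate. An alkoxide of this β-hydroxy ester would risk retro-aldol cleavage, β-elimination and 1,2-silyl migration, so base is avoided; the C–O bond at the stereocentre is not broken.

Step 4
Reactants: 5 methyl (3S)-3-(allyloxy)-4-[(tert-butyldiphenylsilyl)oxy]butanoate
Product: 6 (3S)-3-(allyloxy)-4-[(tert-butyldiphenylsilyl)oxy]butanoic acid
Conditions: LiOH·H2O, THF/H2O, 0 °C → rt; then 1 M HCl to pH 3
Reagents that add atoms: lithium hydroxide, [Li+].[OH-]
Why: Ester saponification by acyl–oxygen cleavage. Cold, dilute hydroxide is used to keep β-elimination of the allyloxy group slow, and the TBDPS ether is stable to it.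

Step 5
Reactants: 6 (3S)-3-(allyloxy)-4-[(tert-butyldiphenylsilyl)oxy]butanoic acid
Product: 8 (4S)-4-(allyloxy)-5-[(tert-butyldiphenylsilyl)oxy]-1-diazopentan-2-one, via mixed isobutyl carbonic anhydride 7 (not isolated)
Conditions: i-BuOCOCl, Et3N, Et2O, −20 °C; then CH2N2 (excess, Et2O), 0 °C → rt
Reagents that add atoms: diazomethane, C=[N+]=[N-] (supplies C5 and the diazo nitrogens); isobutyl chloroformate, CC(C)COC(=O)Cl (its atoms stay only in intermediate 7)
Why: Acylation of diazomethane by a mixed carbonic anhydride, the first stage of an Arndt–Eistert sequence. The anhydride is attacked at the less hindered, more electrophilic acyl carbon, and the carbonate leaving group falls apart, so the acid-sensitive diazoketone forms under neutral conditions.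

Step 6
Reactants: 8 (4S)-4-(allyloxy)-5-[(tert-butyldiphenylsilyl)oxy]-1-diazopentan-2-one
Product: 11 (2R,5S)-2-allyl-5-{[(tert-butyldiphenylsilyl)oxy]methyl}oxolan-3-one, via copper carbene 9 (not isolated), via oxonium ylide 10 (not isolated)
Conditions: Cu(acac)2 (10 mol %), THF, reflux, slow addition of 8
Reagents that add atoms: none
Why: Cu(acac)2 is a divalent copper precatalyst that is probably reduced in the flask to a monovalent copper species; it decomposes the diazoketone with loss of N2 to the electrophilic copper carbene 9 at C5. A lone pair of the allyl ether oxygen on C8 adds to the carbene carbon in a five-membered closure (5-exo with respect to the Cu=C5 bond), which forms O–C5, closes the oxolane and gives the copper-associated oxonium ylide 10. The ylide then undergoes a suprafacial [2,3]-sigmatropic shift through a five-membered envelope transition state: the alkene terminus of the allyl group bonds to C5 (the C5–C4 bond) while the O–CH2 bond breaks, so the former alkene terminus becomes C4. The closest known reaction type is the copper-catalysed tandem oxonium ylide formation and [2,3]-rearrangement of allyloxy-substituted α-diazoketones, an established entry to 2,5-trans-disubstituted oxolan-3-ones. The only new stereocentre, C5, is controlled by the C8 centre: in 10 the O-allyl group lies anti to the silyloxymethyl group on the neighbouring ring carbon, and the suprafacial shift carries it to the same face of C5, trans to the C8 substituent, which makes C5 R. The step needs chemoselectivity for ylide formation over C–H insertion, cyclopropanation of the allyl alkene and carbene dimerisation, and it needs 2,5-trans diastereoselectivity; copper in place of the more reactive Rh2(OAc)4 and slow addition serve the first, the bulky C8 substituent next to oxygen serves the second. A competing [1,2]-shift would give the same constitution, and the neutral medium should keep the C5–H next to the new ketone from epimerising.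

Step 7
Reactants: 11 (2R,5S)-2-allyl-5-{[(tert-butyldiphenylsilyl)oxy]methyl}oxolan-3-one; 12 methyl acrylate
Product: 13 methyl (2E)-4-[(2R,5S)-5-{[(tert-butyldiphenylsilyl)oxy]methyl}-3-oxooxolan-2-yl]but-2-enoate
Conditions: 12 (5 equiv), second-generation Grubbs catalyst RuCl2(=CHPh)(PCy3)(H2IMes) (5 mol %), CH2Cl2, 40 °C
Reagents that add atoms: none
Why: Olefin cross-metathesis of an unhindered terminal alkene with an electron-poor acrylate, which homodimerises slowly, so the cross product should dominate. The terminal carbon of the allyl group leaves and C2 and C1 enter; the conditions are neutral, so C5 is not at risk.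

Step 8
Reactants: 13 methyl (2E)-4-[(2R,5S)-5-{[(tert-butyldiphenylsilyl)oxy]methyl}-3-oxooxolan-2-yl]but-2-enoate
Product: 14 methyl 4-[(2R,5S)-5-{[(tert-butyldiphenylsilyl)oxy]methyl}-3-oxooxolan-2-yl]butanoate
Conditions: H2 (1 atm), 10% Pd/C, EtOAc, rt
Reagents that add atoms: none
Why: Heterogeneous hydrogenation of a conjugated alkene; ketone, ester and silyl ether are inert. Saturating the enoate at once also removes the risk of a vinylogous β-elimination that would open the ring at C5–O.

Step 9
Reactants: 14 methyl 4-[(2R,5S)-5-{[(tert-butyldiphenylsilyl)oxy]methyl}-3-oxooxolan-2-yl]butanoate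
Product: 15 methyl 4-[(2R,5S)-5-{[(tert-butyldiphenylsilyl)oxy]methyl}-3-hydroxyoxolan-2-yl]butanoate (both C3 epimers)
Conditions: NaBH4, MeOH, −20 °C
Reagents that add atoms: none
Why: Borohydride reduces the ketone much faster than the methyl ester at low temperature. The new carbinol centre is removed two steps later, so its configuration does not matter, and C5 is no longer epimerisable once the carbonyl is gone.

Step 10
Reactants: 15 methyl 4-[(2R,5S)-5-{[(tert-butyldiphenylsilyl)oxy]methyl}-3-hydroxyoxolan-2-yl]butanoate (both C3 epimers)
Product: 16 methyl 4-[(2R,5S)-5-{[(tert-butyldiphenylsilyl)oxy]methyl}-3-[(phenoxycarbonothioyl)oxy]oxolan-2-yl]butanoate (both C3 epimers)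
Conditions: PhOC(S)Cl, pyridine, DMAP (cat.), CH2Cl2, rt
Reagents that add atoms: O-phenyl carbonochloridothioate (phenyl chlorothionoformate), S=C(Cl)Oc1ccccc1
Why: Acylation of the secondary alcohol to an aryl thionocarbonate under amine catalysis. It is preferred to a xanthate made with NaH, CS2 and MeI because the strong base could attack the methyl ester.

Step 11
Reactants: 16 methyl 4-[(2R,5S)-5-{[(tert-butyldiphenylsilyl)oxy]methyl}-3-[(phenoxycarbonothioyl)oxy]oxolan-2-yl]butanoate (both C3 epimers)
Product: 17 methyl 4-[(2R,5S)-5-{[(tert-butyldiphenylsilyl)oxy]methyl}oxolan-2-yl]butanoate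
Conditions: Bu3SnH, AIBN (cat.), toluene, 100 °C
Reagents that add atoms: none
Why: Barton–McCombie deoxygenation: the stannyl radical adds to sulfur, the C6–O bond fragments, and the secondary C6 radical takes hydrogen from the tin hydride. The same thionocarbonate chemistry is routine on oxolan-3-ols, and C5 and C8 are not involved.

Step 12
Reactants: 17 methyl 4-[(2R,5S)-5-{[(tert-butyldiphenylsilyl)oxy]methyl}oxolan-2-yl]butanoate
Product: 18 methyl 4-[(2R,5S)-5-(hydroxymethyl)oxolan-2-yl]butanoate
Conditions: TBAF, AcOH, THF, rt
Reagents that add atoms: none
Why: Fluoride-induced cleavage of the silyl ether, driven by the Si–F bond. Acetic acid buffers the alkoxide so that the methyl ester is not attacked.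

Step 13
Reactants: 18 methyl 4-[(2R,5S)-5-(hydroxymethyl)oxolan-2-yl]butanoate
Product: 19 methyl 4-[(2R,5S)-5-formyloxolan-2-yl]butanoate
Conditions: Dess–Martin periodinane, CH2Cl2, 0 °C → rt
Reagents that add atoms: none
Why: Dess–Martin oxidation stops at the aldehyde under nearly neutral conditions. This matters because C8 is now α to a carbonyl and to oxygen, and the crude aldehyde is used directly.

Step 14
Reactants: 19 methyl 4-[(2R,5S)-5-formyloxolan-2-yl]butanoate
Product: 20 methyl 4-[(2R,5S)-5-ethynyloxolan-2-yl]butanoate
Conditions: dimethyl (1-diazo-2-oxopropyl)phosphonate, K2CO3, MeOH, 0 °C → rt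
Reagents that add atoms: dimethyl (1-diazo-2-oxopropyl)phosphonate, CC(=O)C(=[N+]=[N-])P(=O)(OC)OC (its diazo carbon becomes C10)
Why: Ohira–Bestmann alkynylation, a Seyferth–Gilbert homologation: methanolysis releases the diazomethylphosphonate anion, which olefinates the aldehyde, and loss of N2 with a 1,2-hydrogen shift gives the terminal alkyne. The mild carbonate base limits epimerisation at C8, and methanol can only exchange the methyl ester for itself.

Step 15
Reactants: 21 deca-1,9-diyne
Product: 23 (1E)-1-bromodec-1-en-9-yne, via alkenylzirconocene chloride 22 (not isolated)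
Conditions: 21 (3 equiv), Cp2Zr(H)Cl (1 equiv), CH2Cl2, rt; then NBS, 0 °C
Reagents that add atoms: N-bromosuccinimide, O=C1CCC(=O)N1Br (bromine); Cp2Zr(H)Cl, [H][Zr](Cl)(C1C=CC=C1)C1C=CC=C1 (its zirconocene fragment stays only in intermediate 22)
Why: Hydrozirconation–bromination: the zirconium hydride adds syn and anti-Markovnikov to one terminal alkyne, and NBS cleaves the carbon–zirconium bond with retention, which fixes the E geometry. A threefold excess of the diyne keeps double addition low, and the volatile diyne can be recovered.

Step 16
Reactants: 23 (1E)-1-bromodec-1-en-9-yne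
Product: 25 (1E,9E)-1-bromo-10-iododeca-1,9-diene, via alkenylzirconocene chloride 24 (not isolated)
Conditions: Cp2Zr(H)Cl (1.1 equiv), CH2Cl2, rt, short reaction time; then iodine, 0 °C, dark
Reagents that add atoms: iodine, [I][I]; Cp2Zr(H)Cl, [H][Zr](Cl)(C1C=CC=C1)C1C=CC=C1 (its zirconocene fragment stays only in intermediate 24)
Why: The same hydrozirconation, now with iodine as the electrophile; retention in the iodinolysis gives the second E alkene. Terminal alkynes take up the zirconium hydride much faster than 1,2-disubstituted alkenes, so the bromoalkene is expected to survive a slight excess of reagent.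

Step 17
Reactants: 20 methyl 4-[(2R,5S)-5-ethynyloxolan-2-yl]butanoate; 25 (1E,9E)-1-bromo-10-iododeca-1,9-diene
Product: 26 methyl 4-[(2R,5S)-5-[(3E,11E)-12-bromododeca-3,11-dien-1-yn-1-yl]oxolan-2-yl]butanoate (the target)
Conditions: 25 (1.3 equiv), Pd(PPh3)4 (5 mol %), CuI (10 mol %), Et3N, THF (degassed), 0 °C → rt
Reagents that add atoms: none
Why: Sonogashira coupling: zerovalent palladium inserts into the weaker carbon–iodine bond of 25 much faster than into the carbon–bromine bond, the copper acetylide of 20 transmetallates, and reductive elimination joins C10 to C11 with retention of the E geometry. An excess of 25 and a low temperature guard against a second coupling at the bromoalkene; neither stereocentre is involved.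

## Compound list

1 | dimethyl (S)-malate | COC(=O)C[C@@H](C(=O)OC)O | starting material
2 | methyl (3S)-3,4-dihydroxybutanoate | COC(=O)C[C@@H](CO)O | intermediate
3 | methyl (3S)-4-[(tert-butyldiphenylsilyl)oxy]-3-hydroxybutanoate | COC(=O)C[C@@H](CO[Si](c1ccccc1)(c1ccccc1)C(C)(C)C)O | intermediate
4 | allyl 2,2,2-trichloroacetimidate | C=CCOC(=N)C(Cl)(Cl)Cl | starting material
5 | methyl (3S)-3-(allyloxy)-4-[(tert-butyldiphenylsilyl)oxy]butanoate | COC(=O)C[C@@H](CO[Si](c1ccccc1)(c1ccccc1)C(C)(C)C)OCC=C | intermediate
6 | (3S)-3-(allyloxy)-4-[(tert-butyldiphenylsilyl)oxy]butanoic acid | OC(=O)C[C@@H](CO[Si](c1ccccc1)(c1ccccc1)C(C)(C)C)OCC=C | intermediate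
7 | mixed anhydride of 6 with isobutyl hydrogen carbonate (not isolated) | CC(C)COC(=O)OC(=O)C[C@@H](CO[Si](c1ccccc1)(c1ccccc1)C(C)(C)C)OCC=C | intermediate
8 | (4S)-4-(allyloxy)-5-[(tert-butyldiphenylsilyl)oxy]-1-diazopentan-2-one | [N-]=[N+]=CC(=O)C[C@@H](CO[Si](c1ccccc1)(c1ccccc1)C(C)(C)C)OCC=C | intermediate
9 | copper carbene at C5 formed from 8 (acetylacetonate ligand on copper not drawn; not isolated) | [Cu]=CC(=O)C[C@@H](CO[Si](c1ccccc1)(c1ccccc1)C(C)(C)C)OCC=C | intermediate
10 | (5S)-1-allyl-5-{[(tert-butyldiphenylsilyl)oxy]methyl}-3-oxooxolan-1-ium-2-ide, oxonium ylide with O-allyl anti to the C5 substituent (not isolated) | C=CC[O+]1[CH-]C(=O)C[C@H]1CO[Si](c2ccccc2)(c2ccccc2)C(C)(C)C | intermediate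
11 | (2R,5S)-2-allyl-5-{[(tert-butyldiphenylsilyl)oxy]methyl}oxolan-3-one | C=CC[C@@H]1C(=O)C[C@@H](CO[Si](c2ccccc2)(c2ccccc2)C(C)(C)C)O1 | intermediate
12 | methyl acrylate | C=CC(=O)OC | starting material
13 | methyl (2E)-4-[(2R,5S)-5-{[(tert-butyldiphenylsilyl)oxy]methyl}-3-oxooxolan-2-yl]but-2-enoate | COC(=O)/C=C/C[C@@H]1C(=O)C[C@@H](CO[Si](c2ccccc2)(c2ccccc2)C(C)(C)C)O1 | intermediate
14 | methyl 4-[(2R,5S)-5-{[(tert-butyldiphenylsilyl)oxy]methyl}-3-oxooxolan-2-yl]butanoate | COC(=O)CCC[C@@H]1C(=O)C[C@@H](CO[Si](c2ccccc2)(c2ccccc2)C(C)(C)C)O1 | intermediate
15 | methyl 4-[(2R,5S)-5-{[(tert-butyldiphenylsilyl)oxy]methyl}-3-hydroxyoxolan-2-yl]butanoate, both C3 epimers | COC(=O)CCC[C@@H]1C(O)C[C@@H](CO[Si](c2ccccc2)(c2ccccc2)C(C)(C)C)O1 | intermediate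
16 | methyl 4-[(2R,5S)-5-{[(tert-butyldiphenylsilyl)oxy]methyl}-3-[(phenoxycarbonothioyl)oxy]oxolan-2-yl]butanoate, both C3 epimers | COC(=O)CCC[C@@H]1C(OC(=S)Oc2ccccc2)C[C@@H](CO[Si](c2ccccc2)(c2ccccc2)C(C)(C)C)O1 | intermediate
17 | methyl 4-[(2R,5S)-5-{[(tert-butyldiphenylsilyl)oxy]methyl}oxolan-2-yl]butanoate | COC(=O)CCC[C@@H]1CC[C@@H](CO[Si](c2ccccc2)(c2ccccc2)C(C)(C)C)O1 | intermediate
18 | methyl 4-[(2R,5S)-5-(hydroxymethyl)oxolan-2-yl]butanoate | COC(=O)CCC[C@@H]1CC[C@@H](CO)O1 | intermediate
19 | methyl 4-[(2R,5S)-5-formyloxolan-2-yl]butanoate | COC(=O)CCC[C@@H]1CC[C@@H](C=O)O1 | intermediate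
20 | methyl 4-[(2R,5S)-5-ethynyloxolan-2-yl]butanoate | COC(=O)CCC[C@@H]1CC[C@@H](C#C)O1 | intermediate
21 | deca-1,9-diyne | C#CCCCCCCC#C | starting material
22 | chlorobis(cyclopentadienyl)[(1E)-dec-1-en-9-yn-1-yl]zirconium (cyclopentadienyl rings drawn σ-bonded; not isolated) | C#CCCCCCC/C=C/[Zr](Cl)(C1C=CC=C1)C1C=CC=C1 | intermediate
23 | (1E)-1-bromodec-1-en-9-yne | C#CCCCCCC/C=C/Br | intermediate
24 | chlorobis(cyclopentadienyl)[(1E,9E)-10-bromodeca-1,9-dien-1-yl]zirconium (cyclopentadienyl rings drawn σ-bonded; not isolated) | Br/C=C/CCCCCC/C=C/[Zr](Cl)(C1C=CC=C1)C1C=CC=C1 | intermediate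
25 | (1E,9E)-1-bromo-10-iododeca-1,9-diene | Br/C=C/CCCCCC/C=C/I | intermediate
26 | methyl 4-[(2R,5S)-5-[(3E,11E)-12-bromododeca-3,11-dien-1-yn-1-yl]oxolan-2-yl]butanoate | COC(=O)CCC[C@@H]1CC[C@@H](C#C/C=C/CCCCCC/C=C/Br)O1 | target

## Step count and risk

Total step count: 17. Longest linear sequence: 15 steps (steps 1 to 14, then step 17); steps 15 and 16 form the two-step side branch.

Least certain steps:

Step 6 (key step). The carbene may be diverted before the ylide forms: insertion into the allylic O–CH2 bond, cyclopropanation of the allyl alkene, or dimerisation if the diazoketone accumulates. The trans selectivity may also erode if the allyl group on oxygen is not held anti to the C8 substituent, or if C5 epimerises next to the ketone during purification. The fallback drops the carbene chemistry and the C6 ketone altogether. It sets out from hydroxy ester 3 and comes back to the route at silyl ether 17. Reduction of the ester of 3 with LiBH4 gives (S)-4-[(tert-butyldiphenylsilyl)oxy]butane-1,3-diol F1. Selective sulfonylation of its primary hydroxyl (TsCl, pyridine, 0 °C) gives (S)-4-[(tert-butyldiphenylsilyl)oxy]-3-hydroxybutyl 4-methylbenzenesulfonate F2. Displacement with vinylmagnesium bromide under CuI catalysis gives (S)-1-[(tert-butyldiphenylsilyl)oxy]hex-5-en-2-ol F3, in which the carbinol is C8 and the alkene is C5=C4. Aerobic oxidative cyclisation with Co(modp)2 (a divalent cobalt complex; modp is 1-morpholinocarbamoyl-4,4-dimethyl-1,3-pentanedionate), O2 and t-BuOOH in i-PrOH is a known, strongly 2,5-trans-selective closure of pent-4-en-1-ols. It should give [(2S,5S)-5-{[(tert-butyldiphenylsilyl)oxy]methyl}oxolan-2-yl]methanol F4. Iodination (iodine, PPh3, imidazole) gives tert-butyl{[(2S,5S)-5-(iodomethyl)oxolan-2-yl]methoxy}diphenylsilane F5. A radical conjugate addition of the C4 radical to methyl acrylate 12 (Bu3SnH, AIBN) forms C4–C3 and gives 17.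

Step 17. The palladium may fail to discriminate between the two vinyl halides, above all late in the reaction, when the product's own bromoalkene competes for the catalyst and a second coupling sets in. Copper-mediated oxidative dimerisation of alkyne 20 may also compete if oxygen is not excluded. The fallback removes the dihalide: it sets out from alkyne 20 and comes back at target 26. Hydrozirconation–iodination of commercial non-8-yn-1-ol (Cp2Zr(H)Cl, 2.2 equiv, then iodine) gives (E)-9-iodonon-8-en-1-ol F6, which has a single halide. Sonogashira coupling of F6 with 20 gives methyl 4-[(2R,5S)-5-[(3E)-11-hydroxyundec-3-en-1-yn-1-yl]oxolan-2-yl]butanoate F7. Dess–Martin oxidation gives methyl 4-[(2R,5S)-5-[(3E)-11-oxoundec-3-en-1-yn-1-yl]oxolan-2-yl]butanoate F8. A Takai-type bromo-olefination of F8 with CHBr3 and CrBr2 (divalent chromium) installs C20 and the E bromoalkene last and gives 26.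

Step 16. The zirconium hydride may add to the bromoalkene of 23 as well as to the alkyne; β-elimination of bromide from the resulting alkylzirconium would remove the bromine. The fallback changes the metal: it sets out from bromo-enyne 23 and comes back at diene 25. Hydroboration of the terminal alkyne with catecholborane, which leaves vinyl bromides alone, gives 2-[(1E,9E)-10-bromodeca-1,9-dien-1-yl]-1,3,2-benzodioxaborole F9. Hydrolysis gives [(1E,9E)-10-bromodeca-1,9-dien-1-yl]boronic acid F10. Treatment of F10 with NaOH and then iodine replaces boron by iodine with retention and gives 25.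

Step 14. The carbonate–methanol medium may epimerise C8 of the α-alkoxy aldehyde before the homologation takes place, which would erode the trans relationship set in step 6. The fallback avoids exposing the aldehyde to base: it sets out from aldehyde 19 and comes back at alkyne 20. Dibromo-olefination with CBr4 and PPh3 gives methyl 4-[(2R,5S)-5-(2,2-dibromoethenyl)oxolan-2-yl]butanoate F11. Hydrogenolysis with Bu3SnH and catalytic Pd(PPh3)4 (zerovalent palladium) removes the bromine trans to the ring and gives methyl 4-[(2R,5S)-5-[(Z)-2-bromoethenyl]oxolan-2-yl]butanoate F12. Anti-elimination of HBr from F12 with TBAF in DMF gives 20; the organolithium step of a Corey–Fuchs sequence, which the methyl ester would not tolerate, is not needed.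

## Further compounds

F1 | step 6 | (S)-4-[(tert-butyldiphenylsilyl)oxy]butane-1,3-diol | OCC[C@@H](CO[Si](c1ccccc1)(c1ccccc1)C(C)(C)C)O
F2 | step 6 | (S)-4-[(tert-butyldiphenylsilyl)oxy]-3-hydroxybutyl 4-methylbenzenesulfonate | Cc1ccc(cc1)S(=O)(=O)OCC[C@@H](CO[Si](c1ccccc1)(c1ccccc1)C(C)(C)C)O
F3 | step 6 | (S)-1-[(tert-butyldiphenylsilyl)oxy]hex-5-en-2-ol | C=CCC[C@@H](CO[Si](c1ccccc1)(c1ccccc1)C(C)(C)C)O
F4 | step 6 | [(2S,5S)-5-{[(tert-butyldiphenylsilyl)oxy]methyl}oxolan-2-yl]methanol | OC[C@@H]1CC[C@@H](CO[Si](c2ccccc2)(c2ccccc2)C(C)(C)C)O1
F5 | step 6 | tert-butyl{[(2S,5S)-5-(iodomethyl)oxolan-2-yl]methoxy}diphenylsilane | IC[C@@H]1CC[C@@H](CO[Si](c2ccccc2)(c2ccccc2)C(C)(C)C)O1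
F6 | step 17 | (E)-9-iodonon-8-en-1-ol | OCCCCCCC/C=C/I
F7 | step 17 | methyl 4-[(2R,5S)-5-[(3E)-11-hydroxyundec-3-en-1-yn-1-yl]oxolan-2-yl]butanoate | COC(=O)CCC[C@@H]1CC[C@@H](C#C/C=C/CCCCCCCO)O1
F8 | step 17 | methyl 4-[(2R,5S)-5-[(3E)-11-oxoundec-3-en-1-yn-1-yl]oxolan-2-yl]butanoate | COC(=O)CCC[C@@H]1CC[C@@H](C#C/C=C/CCCCCCC=O)O1
F9 | step 16 | 2-[(1E,9E)-10-bromodeca-1,9-dien-1-yl]-1,3,2-benzodioxaborole | Br/C=C/CCCCCC/C=C/B1Oc2ccccc2O1
F10 | step 16 | [(1E,9E)-10-bromodeca-1,9-dien-1-yl]boronic acid | Br/C=C/CCCCCC/C=C/B(O)O
F11 | step 14 | methyl 4-[(2R,5S)-5-(2,2-dibromoethenyl)oxolan-2-yl]butanoate | COC(=O)CCC[C@@H]1CC[C@@H](C=C(Br)Br)O1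
F12 | step 14 | methyl 4-[(2R,5S)-5-[(Z)-2-bromoethenyl]oxolan-2-yl]butanoate | COC(=O)CCC[C@@H]1CC[C@@H](/C=C\Br)O1
A1 | alternative 1 | (8E)-dodec-8-en-10-yn-1-yl 4-[(2R,5S)-5-(prop-1-yn-1-yl)oxolan-2-yl]butanoate | CC#C/C=C/CCCCCCCOC(=O)CCC[C@@H]1CC[C@@H](C#CC)O1
A2 | alternative 1 | 19-membered macrolactone of 4-[(2R,5S)-5-[(3E)-11-hydroxyundec-3-en-1-yn-1-yl]oxolan-2-yl]butanoic acid (C1 carboxyl esterified by the C19 hydroxyl) | O=C1CCC[C@@H]2CC[C@@H](C#C/C=C/CCCCCCCO1)O2
A3 | alternative 2 | meso-1,2:5,6-diepoxyhexane, (2R)-2-{2-[(2S)-oxiran-2-yl]ethyl}oxirane | C(C[C@@H]1CO1)C[C@H]1CO1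
A4 | alternative 2 | (2S,5S)-oxolane-2,5-diyldimethanol | OC[C@@H]1CC[C@@H](CO)O1
A5 | alternative 3 | (3S)-1-(triisopropylsilyl)hept-6-en-1-yn-3-ol | C=CCC[C@@H](C#C[Si](C(C)C)(C(C)C)C(C)C)O
A6 | alternative 3 | methyl 4-[(2R,5S)-5-[(triisopropylsilyl)ethynyl]oxolan-2-yl]butanoate | COC(=O)CCC[C@@H]1CC[C@@H](C#C[Si](C(C)C)(C(C)C)C(C)C)O1
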